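Fractions of the charge were my unit, and in that unit chain length is a division: the fraction of free monomer reacted, over the fraction charged as initiator, provided each initiator begins one chain.

| flask | free monomer | initiator | remark | time |
|---|---|---|---|---|
| autumn | 0.020 M | 0.1 mol% | run made earlier |  |
| spring | 0.020 M | 0.42 mol% | run made earlier |  |
| winter | 0.010 M | 0.21 mol% | run made earlier |  |
| green | 0.020 M | 0.21 mol% |  | 40 min |
| amber | 0.020 M | 0.21 mol% |  | 20 min |

- autumn (time / min: monomer in chains / %): 6.00: 4.6; 12.0: 13.3; 20.0: 21.7; 25.0: 29.9; 30.0: 35.1
- spring (time / min: monomer in chains / %): 3.00: 4.8; 8.00: 25.9; 15.0: 50.5; 25.0: 71.3; 30.0: 76.3
- winter (time / min: monomer in chains / %): 2.50: 1.0; 5.00: 3.6; 10.0: 6.8; 15.0: 11.6; 30.0: 25.4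

(scatter of a reading: 1 percentage point)

- which of the two ends with the longer chains by the average number of monomer units in a chain (chains begun, living or dead) ("neither" if they lie within 10%) (green / amber / neither)
- average number of monomer units in a chain (chains begun, living or dead) at the end, green
- average number of monomer units in a chain (chains begun, living or dead) at the end, amber

- the average divides the monomer in chains by the number of chains begun, living and dead together
- steps thought possible: free monomer + initiator -> living end + monomer in chains; monomer in chains + living end -> free monomer + living end; free monomer + living end -> monomer in chains + living end; initiator + monomer in chains -> spent initiator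
- the earlier runs do not show the number of chains; that part of a forecast is a guess

I called the reciprocal of the loading the length ceiling, the units per chain if the whole charge of free monomer entered chains and each initiator had begun one: 476 for green and amber alike. Length is the ceiling times the fraction reacted, so I needed that fraction at each time. The earlier runs show no chains, so one chain per initiator was a guess.

My first way was a pseudo-first-order law, with the living ends steady and free monomer falling by a constant fraction of itself each minute. Autumn's readings at 12.0 min and 30.0 min gave 0.0161 min⁻¹ and, run backwards, a lag of 3.13 min, shorter than amber's time. Scaled by loading to 0.0338 min⁻¹, this gave 71.2% for green and 43.4% for amber. The same law put spring's last reading at 83.7%, but spring read 76.3%, less than the law said. This way knows no end state, so I held it as an upper bound.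

My second way used spring as a faster clock. Spring carries twice green's initiator, so after the lag its time should run double, and green's 40 min becomes spring's 21.6 min, amber's 20 min spring's 11.6 min. Straight lines between spring's readings gave 64.2% and 38.4%. Spring's curve bends over and a straight line lies under such a curve, so I held these as lower bounds.

Each way erred in a known direction, so I took the middles, 67.7% and 40.9%. Times the ceiling, these made green 322 and amber 195, green longer by more than the margin.

The forecast said green, with 312 (275 to 390) and 195 (165 to 245), on “reversible propagation with an equilibrium monomer level”.

The flask gave green, green 325 and amber 204.

    free monomer + initiator → living end + monomer in chains (k = 0.190 M⁻¹ s⁻¹)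
    monomer in chains + living end → free monomer + living end, rate k2*[living end] as long as [monomer in chains] is above zero (k = 0.0410 s⁻¹)
    free monomer + living end → monomer in chains + living end, rate k3*[living end]*[free monomer] (k = 16.5 M⁻¹ s⁻¹)
    initiator + monomer in chains → spent initiator (k = 0.0255 M⁻¹ s⁻¹)

Green stood at 67.1% monomer in chains with 0.21% of its initiator left, and the ceiling times that fraction makes 320. A neighbour of green charged with 0.0050 M of free monomer has the same loading and so the same ceiling. It reached 11.4% monomer in chains with 11% of its initiator unused, so counting only the chains begun, the ceiling gives 61.2, and that flask gave 61.5.

The runs come from a simulation with constants of no real substance, and the scatter is random.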